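(The earlier runs and the new flask were generated by integration from invented constants; the scatter is artificial.)

In the blue run, which is the very flask asked about, the over-reaction product rose by 10 percentage points between 0.500 min and 1.00 min with 8.5% of target present, faster than between 3.00 min and 4.00 min, when it rose by 0.1 points with 10.2% of target present.

all flasks: starting material 0.20 mM; free catalyst 30 µM
- blue: second substrate 0.20 mM; partner 0.21 mM; capture agent 0.010 mM; the very flask that is asked about, followed so far
- flask: second substrate 0.200 mM; partner 0.210 mM; capture agent 0.0100 mM; time 30 min

blue run (percent of the starting material charged)

| time / min | target / % | over-reaction product / % |
|---|---|---|
| 0.200 | 5.8 | 5.1 |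
| 0.500 | 8.1 | 17.7 |
| 1.00 | 8.5 | 27.9 |
| 1.50 | 10.2 | 32.4 |
| 2.00 | 9.6 | 33.6 |
| 3.00 | 10.4 | 34.7 |
| 4.00 | 10.2 | 34.8 |

(readings scatter by 0.3 percentage points)

- what was read earlier has a scatter of 0.3 percentage points, one standard deviation
- a reading or a percentage of target counts all its forms, free or not
- the reaction counts as stopped when no species that holds the starting material changes by six tenths of a point or more over the second half of the time

- why nothing more happens at 30 min, or that something still does (the partner has run out first / forward and back rates have come level / all of the starting material has reacted / it is still moving / no working catalyst is left)
- how much target there is at 30 min, in percent of the starting material charged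
- how much over-reaction product there is at 30 min, in percent of the starting material charged

I read the over-reaction product as target plus one more partner, so a stop with target still standing pointed to the partner before the catalyst. But did the charge allow that? I followed one molecule of starting material: it spends one partner to become target and, at the next fork, a second to become over-reaction product, so the last readings had cost 0.160 mM of the 0.21 mM charged. That raised the next question, for 0.0504 mM of the charge stood unaccounted for, and I called this the partner gap, the charge less what target and over-reaction product hold. I assigned the gap, as a guess from the charges, to the other fork, the second substrate, of whose charge it is a quarter. I therefore committed to the partner as limiting reagent, and to target and over-reaction product staying at those last readings at 30 min.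

The forecast gave 10.2% of target, 34.9% of over-reaction product and the ending "no working catalyst is left", holding that the stop “points to catalyst death or poisoning”.

The flask gave 9.98% of target and 34.8% of over-reaction product, and its ending was "the partner has run out first", with 0% of the partner left at 30.0 min. Second product in the flask stood at 0.0508 mM at that time, close to the partner gap of 0.0504 mM reckoned from the readings.

    starting material + free catalyst ⇌ catalyst intermediate A (K = 12000 /M, k = 1300 /M/s)
    partner + catalyst intermediate A → free catalyst + target (k = 1590 /M/s)
    second substrate + free catalyst ⇌ catalyst intermediate B (K = 6600 /M, k = 2210 /M/s)
    partner + catalyst intermediate B → free catalyst + second product (k = 706 /M/s)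
    partner + target → over-reaction product (k = 708 /M/s)
    catalyst intermediate A + capture agent → trapped intermediate (k = 303 /M/s)
    crystals ⇌ target, rate k7*(cs7 - [target]) while solid is left; crystals form when [target] > cs7 (solubility = 0.170 mM, k = 0.226 /s)

For the neighbour charged with 0.080 mM of second substrate, taking the same share of its own charge, 25.2%, gives an estimated partner gap of 0.0202 mM, leaving 0.190 mM for target and over-reaction product. That neighbour computed 0.0243 mM of second product, more than this estimate, with 11.5% of target and 40.7% of over-reaction product, which hold 0.186 mM of partner.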